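## The problem

Target 20 is a 6-oxabicyclo[3.2.2]non-3-ene-2,7-dione: a seven-membered carbocycle (C1, C2, C3, C4, C5, C9, C8) whose C1 and C5 are spanned by a lactone (O6–C7). C5 is therefore at once a ring carbon, a methyl ketal carbon and the alkoxy carbon of the lactone (a pseudo-ester), and C1 lies between the ring ketone C2 and the lactone carbonyl C7. The four stereocentres (1R,5S,8R,9R) are not independent, because the bridge ties C1 and C5 together. What must be set is the absolute configuration of the aryl carbon C8, the trans relation of aryl and methyl across C8–C9, and the face of the carbocycle that the lactone spans (aryl on the lactone side, methyl on the enone side). C8 is the only centre that can be placed on a flat precursor by a catalyst, and it must then direct C9 and the bridge face. The acyloxy ketal is labile to acid and nucleophiles, C1 is a β-keto ester carbon that decarboxylates once the lactone is open, the 2-allyl enone can slip into conjugation, and the trimethoxyarene does not tolerate strong Lewis acids. The enabling feature is that, with the stereocentres removed, the carbocycle C2(=O)/C3/C4/C5(OMe)/C9(Me)/C8/C1(CO2R) is a 4-methoxytropone with an ester next to the carbonyl. C1, C8, C9 and C5, with their ester, H, methyl and methoxy substituents, are C3–C6 of a 6-methoxy-5-methyl-2-pyrone-3-carboxylate, and C2, C3, C4 are the three carbons of a cyclopropenone ketal.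

## Retrosynthesis

**C3–allyl bond (20 ⇒ 19 ⇒ 18).** The allyl group is removed first, through iodide 19 back to enone 18. Carrying it from the start would require an allyl-substituted cyclopropenone ketal, which opens to two different vinylcarbenes and doubles the orientation problem of the key step; it would also expose a terminal alkene to the rhodium and iodine chemistry in between. 18 lacks only these three carbons. The forward steps are α-iodination of an enone whose other α-carbon is a bridgehead and cannot enolise, and a cross-coupling mild enough not to isomerise the product.

**O6–C5 and C9–H bonds (18 ⇒ 17 ⇒ 16).** These two bonds are cut together: 18 is the adduct of the carboxyl group of acid 17 across its own C5=C6 enol ether. The neighbouring cut, O-methylation of a bridged lactol, needs the free 1,4-dione and leaves the bridge face and the methyl configuration to an equilibrium of unknown position. In the addition mode one carboxyl group delivers both H and O to the same face. 17 is monocyclic with a single fixed stereocentre; being a β-keto acid it is not stored but released with fluoride from the 2-(trimethylsilyl)ethyl ester 16. The forward reaction must outrun decarboxylation and must run without an external strong acid, which would open a stepwise pathway to the other bridge face.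

**Aryl–C7 bond (16 ⇒ 14 + 15).** Removing the aryl group gives tropone 14 and boronic acid 15. The carbon concerned is β to both the ring carbonyl and the ester, so in 14 it is the most electrophilic CH of the ring. Placing the aryl group on the pyrone instead would hinder the cycloaddition at the neighbouring carbon and leave the stereocentre to an asymmetric reduction of a tetrasubstituted tropone bond. 14 is achiral and flat. The forward reaction must select this CH among the ring positions and one of its two faces.

**Ketal (14 ⇒ 13).** 14 is the hydrolysis product of cycloheptatriene ketal 13; nothing else changes.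

**Two ring C–C bonds (13 ⇒ 6 + 11, through 12).** 13 is cut at the bond from its ketal carbon to the ester-bearing carbon and at the bond from the adjacent CH=CH unit to the methoxy-bearing carbon. With the lost carboxyl bridge restored this is bridged lactone 12, the [4+3] adduct of pyrone 6 and the vinylcarbene from cyclopropenone ketal 11. 12 already has the bicyclic skeleton of 20, but with a C8=C9 double bond where the aryl/methyl pair must go and an extra ester on the bridgehead, so it is allowed to decarboxylate. Against stepwise annulations of an acyclic chain, this cut forms the ring and places ester, methyl and methoxy on the right carbons in one operation from two small achiral pieces. The forward reaction must show the right orientation and periselectivity.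

**Pyrone (6 ⇒ 5 ⇒ 3 + 4; 3 ⇒ 1 + 2).** 6 is opened at the ring O–C2 bond to half ester 5, whose only free carboxyl becomes C2. An all-ester analogue of 5 could close in either direction and give the isomeric pyrone with methyl and ester exchanged, which is why the half acid is used. 5 comes from the dioxanedione 3 and alcohol 4, a step that also lets the ester group be chosen for the end game. 3 is the addition–elimination product of the enolate of 1 with 2.

**Cyclopropenone ketal (11 ⇒ 9 ⇒ 7 + 8, through 10).** 11 arises by double dehydrochlorination of bis(chloromethyl) ketal 9, through chlorocyclopropane 10; 9 is the ketal of 7 with diol 8.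

## Roads not taken

**Alternative 1:** The cut is the C4–C5 bond. Forward, the iodoalkene of anhydride A2 would be converted under Nozaki–Hiyama–Kishi conditions into an alkenylchromium species that adds to the distal anhydride carbonyl, closing the carbocycle and giving lactol A1 directly in its bridged form.
- Merits: the aryl, methyl and carboxyl-bearing centres are fixed on a six-membered anhydride before any bridging, so the face of the lactone bridge is not in question, and the allyl group is present from the start.
- Weak points: A2 carries three contiguous stereocentres, a carbinol and a (Z)-iodoalkene, and needs a long linear preparation. Alkenylchromium reagents are selective for aldehydes and add poorly to anhydrides. The nearer carbonyl offers a competing five-membered closure. A1 still needs desilylation, oxidation at C2 and O-methylation of a lactol that can open to a β-keto acid.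
- Comparison: in bridge-face control this road is better than the chosen one, which depends on the syn-addition argument of step 9. The chosen plan sets against it a ring-forming step with close precedent, flat intermediates with one stereocentre to set, and roughly half the step count.

**Alternative 2:** The cuts are the aryl–C8 bond and the C1–C2 bond, with no ring closed. Forward, an aryl cuprate adds to lactone A4 anti to its methyl group and the enolate is trapped by enal A5, giving A3.
- Merits: the absolute configuration comes from the chiral pool, and the 4,5-trans and 3,4-trans relations follow from substrate control in a well-precedented reaction class.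
- Weak points: the seven-membered ring is still unmade and would need a closure of the kind used in alternative 1. The lactone of A3 is not the lactone of the target, since its alkoxy carbon is a CH2 that must be raised to the carboxyl level. Several redox and protecting-group steps follow, and the carbinol centre is formed without control before being oxidised away.
- Comparison: the early stereocontrol is more secure than a new catalytic arylation of a tropone. The chosen plan has only one catalyst-controlled centre to set against that, but it buys the ring, the oxidation pattern and the lactone carbon in a single step and is far shorter.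

**Alternative 3:** The cuts are both C–C bonds of the aryl carbon (C8–C1 and C8–C9). Forward, aldehyde A8 condenses with the active methylene of enedione A7 (Knoevenagel), and the ethyl-ketone α-carbon then adds to the arylidene (intramolecular Michael addition) to give A6.
- Merits: it is the shortest route on paper, from a cheap aldehyde, and it carries the allyl group from the start, so no iodination and no tin reagent are needed.
- Weak points: A7 is a (Z)-ene-1,4-dione that isomerises to the (E)-form, which cannot cyclise, and is itself a strong Michael acceptor. Three enolisable positions compete in the condensation. The seven-membered endo closure is reversible, gives relative configuration only under thermodynamic control, and offers no handle for absolute configuration unless a chiral catalyst is found. A6 must still be turned into the methoxy lactone, which meets the same bridge-face question, now with a free 1,4-dione.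
- Comparison: in step count and in avoiding tin this road is better. The chosen plan is longer by the late allylation, but it has a defined source of absolute configuration and forms the ring by an irreversible cycloaddition.

Key step: step 6

Assumption: compound 2 is taken as a purchased reagent (it is otherwise made in one operation from 2,2-dimethyl-1,3-dioxane-4,6-dione and trimethyl orthoformate), and the antipode of the diene ligand in step 8 is used if the enantiomer written delivers the aryl group to the wrong face.

Step 1
Reactants: 1 methyl propanoate; 2 5-(methoxymethylidene)-2,2-dimethyl-1,3-dioxane-4,6-dione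
Product: 3 5-[(E)-3-methoxy-2-methyl-3-oxoprop-1-enyl]-2,2-dimethyl-1,3-dioxane-4,6-dione
Conditions: LiN(SiMe3)2, THF, −78 °C; then 2, −78 → 0 °C; cold 1 M HCl
Reagents that add atoms: none
Why: Addition–elimination of an ester lithium enolate at the alkoxymethylene carbon; the methoxide released deprotonates the product to a delocalised anion, which guards against a second addition, and the silylamide base leaves no amine that could add to 2; the tautomer and alkene geometry of 3 are immaterial because step 3 passes through the common dienolate.

Step 2
Reactants: 3; 4 2-(trimethylsilyl)ethanol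
Product: 5 (E)-5-methoxy-4-methyl-5-oxo-2-{[2-(trimethylsilyl)ethoxy]carbonyl}pent-3-enoic acid (racemic)
Conditions: toluene, 80 °C
Reagents that add atoms: none
Why: Alcoholysis of a 5-monosubstituted dioxanedione: the primary alcohol opens the ring and acetone is lost, leaving a malonic half ester with exactly one free carboxyl; the temperature is kept below that at which the half acid decarboxylates.

Step 3
Reactants: 5
Product: 6 2-(trimethylsilyl)ethyl 6-methoxy-5-methyl-2-oxo-2H-pyran-3-carboxylate
Conditions: (CF3CO)2O, Et3N, CH2Cl2, −20 → 0 °C
Reagents that add atoms: none
Why: Enol-lactonisation: the mixed anhydride of the only free carboxyl is attacked by the oxygen of the methyl ester dienolate in a six-membered closure, so the methyl ester carbon becomes C6 with its methoxy group and the activated carboxyl becomes C2; the amine lets both alkene isomers equilibrate through the dienolate or the ketene, and no isomeric pyrone can form.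

Step 4
Reactants: 7 1,3-dichloropropan-2-one; 8 2,2-dimethylpropane-1,3-diol
Product: 9 2,2-bis(chloromethyl)-5,5-dimethyl-1,3-dioxane
Conditions: TsOH·H2O (cat.), benzene, reflux, Dean–Stark trap
Reagents that add atoms: none
Why: Acid-catalysed ketalisation driven by azeotropic removal of water; the six-membered neopentyl ketal is the one that later stabilises the vinylcarbene.

Step 5
Reactants: 9
Product: 11 6,6-dimethyl-4,8-dioxaspiro[2.5]oct-1-ene, via 1-chloro-6,6-dimethyl-4,8-dioxaspiro[2.5]octane 10 (not isolated)
Conditions: NaNH2 (3 equiv), liquid NH3, −50 → −35 °C; NH4Cl
Reagents that add atoms: none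
Why: 1,3-Dehydrochlorination (α-deprotonation and intramolecular displacement) gives chlorocyclopropane 10, and E2 elimination then gives the cyclopropene, which the excess amide holds as its sodium salt until the quench.

Step 6
Reactants: 6; 11
Product: 13 2-(trimethylsilyl)ethyl 10-methoxy-3,3,9-trimethyl-1,5-dioxaspiro[5.6]dodeca-7,9,11-triene-7-carboxylate, via bridged lactone cycloadduct 12 (not isolated)
Conditions: 11 (2–3 equiv), benzene, 75–80 °C, sealed vessel, argon, dark
Reagents that add atoms: none
Why: On warming, 11 opens reversibly to a π-delocalised singlet vinylcarbene, a three-carbon dipole that is nucleophilic at the carbene carbon and cationic at the dialkoxy carbon. This species adds across C3 and C6 of pyrone 6, the termini of the electron-poor diene, to give bridged lactone 12, which loses carbon dioxide by retro-[4+2] at the reaction temperature and leaves cycloheptatriene ketal 13. The closest known reaction type is the thermal [4+3] cycloaddition of cyclopropenone ketals with ester-substituted 2-pyrones followed by decarboxylation, applied here to a 6-alkoxy member of that class. The seven-membered carbocycle is closed by the intermolecular [4+3] cycloaddition itself, both ring bonds (carbene carbon to C6, ketal carbon to C3) forming in that event; the lactone bridge of 12 is the pyrone ring carried along, not a new closure. No stereocentre results, because both bridgeheads of 12 become trigonal on decarboxylation. The step needs orientation (carbene carbon to C6, ketal carbon to C3) and periselectivity ([4+3] rather than addition to the C3=C4 bond or Diels–Alder reaction of the intact cyclopropene). Orientation is secured by C6 being the vinylogous acceptor terminus for both the ring carbonyl and the C3 ester, with C3 taking up the malonate-like negative charge that collapses on the dialkoxy cation. Periselectivity is secured by working at 75–80 °C, where the carbene manifold operates, although the C6 methoxy and C5 methyl groups make C6 less electrophilic and more hindered than in the known cases.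

Step 7
Reactants: 13
Product: 14 2-(trimethylsilyl)ethyl 4-methoxy-3-methyl-7-oxocyclohepta-1,3,5-triene-1-carboxylate
Conditions: AcOH/THF/H2O (3:1:1), 25 °C
Reagents that add atoms: water, O
Why: Ketal hydrolysis through an alkoxytropylium ion, which makes tropone ketals unusually easy to cleave; the ring methoxy group (a vinylogous ester once the tropone exists) and the silylethyl ester are stable to dilute acetic acid.

Step 8
Reactants: 14; 15 (3,4,5-trimethoxyphenyl)boronic acid
Product: 16 2-(trimethylsilyl)ethyl (7R)-5-methoxy-6-methyl-2-oxo-7-(3,4,5-trimethoxyphenyl)cyclohepta-3,5-diene-1-carboxylate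
Conditions: [RhCl(C2H4)2]2 (2.5 mol %), (1R,4R)-2,5-diphenylbicyclo[2.2.2]octa-2,5-diene (5.5 mol %), KOH (0.2 equiv), 1,4-dioxane/H2O (10:1), 30 °C
Reagents that add atoms: none
Why: Proposed new method: the aryl–rhodium species formed by transmetalation should insert the C1=C2 bond of 14, whose CH (C2 of 14, C7 of 16) is β to both the ring carbonyl and the ester, giving the rhodium enolate of a β-keto ester that water protonates; the chiral diene distinguishes the two faces of the flat tropone and so sets C7, and the product is at once enolised (C1 is left as an epimer/enol mixture), which blocks a second addition; the closest known reaction type is the rhodium/chiral diene-catalysed asymmetric 1,4-addition of arylboronic acids to cyclic enones and alkylidene 1,3-dicarbonyl acceptors (Hayashi–Miyaura reaction), not yet shown on tropones.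

Step 9
Reactants: 16
Product: 18 (1R,5R,8R,9R)-5-methoxy-9-methyl-8-(3,4,5-trimethoxyphenyl)-6-oxabicyclo[3.2.2]non-3-ene-2,7-dione, via free β-keto acid 17 (not isolated)
Conditions: Bu4NF, THF, 0 °C; NaH2PO4 buffer (pH 4), extraction; then benzene, 25 °C
Reagents that add atoms: none
Why: Fluoride-induced fragmentation frees the carboxyl without acid or strong base, and acid 17 then adds across its own C5=C6 enol ether (intramolecular Markovnikov hydroacyloxylation, transannular six-membered lactone closure): the carboxyl protonates C6 and its oxygen closes on C5 from the same face, so the methyl group is pushed to the opposite face. C1 epimerises through the enol, and only the epimer with carboxyl cis to aryl closes without eclipsing aryl and methyl on the new two-carbon bridge, so C1, C5 and C9 should all be set by the aryl centre (Curtin–Hammett selection); the C5 descriptor of 18 is R only because the unsubstituted enone changes the priorities.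

Step 10
Reactants: 18
Product: 19 (1R,5S,8R,9R)-3-iodo-5-methoxy-9-methyl-8-(3,4,5-trimethoxyphenyl)-6-oxabicyclo[3.2.2]non-3-ene-2,7-dione
Conditions: I2, pyridine, CH2Cl2, 0 → 25 °C
Reagents that add atoms: iodine, II
Why: α-Iodination of an enone by reversible conjugate addition of pyridine, iodination of the resulting enolate and elimination (Baylis–Hillman-type mechanism); the other α-carbon, C1, is a bridgehead that cannot enolise (Bredt's rule), and the acyloxy ketal tolerates the weakly basic medium.

Step 11
Reactants: 19
Product: 20 (1R,5S,8R,9R)-5-methoxy-9-methyl-3-(prop-2-enyl)-8-(3,4,5-trimethoxyphenyl)-6-oxabicyclo[3.2.2]non-3-ene-2,7-dione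
Conditions: allylSnBu3, Pd2(dba)3 (5 mol %), AsPh3 (20 mol %), CuI (10 mol %), DMF, 25–40 °C
Reagents that add atoms: allyltributylstannane, C=CC[Sn](CCCC)(CCCC)CCCC
Why: Stille coupling of an α-iodoenone with an allylstannane; the arsine ligand and CuI speed transmetalation so the reaction runs near room temperature, which limits migration of the allyl double bond into conjugation and leaves the acyloxy ketal untouched.

## Compound list

1 | methyl propanoate | CCC(=O)OC | starting material
2 | 5-(methoxymethylidene)-2,2-dimethyl-1,3-dioxane-4,6-dione | COC=C1C(=O)OC(C)(C)OC1=O | starting material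
3 | 5-[(E)-3-methoxy-2-methyl-3-oxoprop-1-enyl]-2,2-dimethyl-1,3-dioxane-4,6-dione | COC(=O)/C(C)=C/C1C(=O)OC(C)(C)OC1=O | intermediate
4 | 2-(trimethylsilyl)ethanol | C[Si](C)(C)CCO | starting material
5 | (E)-5-methoxy-4-methyl-5-oxo-2-{[2-(trimethylsilyl)ethoxy]carbonyl}pent-3-enoic acid (racemic) | COC(=O)/C(C)=C/C(C(=O)O)C(=O)OCC[Si](C)(C)C | intermediate
6 | 2-(trimethylsilyl)ethyl 6-methoxy-5-methyl-2-oxo-2H-pyran-3-carboxylate | COC1=C(C)C=C(C(=O)OCC[Si](C)(C)C)C(=O)O1 | intermediate
7 | 1,3-dichloropropan-2-one | ClCC(=O)CCl | starting material
8 | 2,2-dimethylpropane-1,3-diol | CC(C)(CO)CO | starting material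
9 | 2,2-bis(chloromethyl)-5,5-dimethyl-1,3-dioxane | CC1(C)COC(CCl)(CCl)OC1 | intermediate
10 | 1-chloro-6,6-dimethyl-4,8-dioxaspiro[2.5]octane (racemic) | CC1(C)COC2(CC2Cl)OC1 | intermediate
11 | 6,6-dimethyl-4,8-dioxaspiro[2.5]oct-1-ene | CC1(C)COC2(C=C2)OC1 | intermediate
12 | 2-(trimethylsilyl)ethyl 5-methoxy-5',5',9-trimethyl-7-oxospiro[6-oxabicyclo[3.2.2]nona-3,8-diene-2,2'-[1,3]dioxane]-1-carboxylate (racemic) | COC12OC(=O)C(C(=O)OCC[Si](C)(C)C)(C=C1C)C1(OCC(C)(C)CO1)C=C2 | intermediate
13 | 2-(trimethylsilyl)ethyl 10-methoxy-3,3,9-trimethyl-1,5-dioxaspiro[5.6]dodeca-7,9,11-triene-7-carboxylate | COC1=C(C)C=C(C(=O)OCC[Si](C)(C)C)C2(OCC(C)(C)CO2)C=C1 | intermediate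
14 | 2-(trimethylsilyl)ethyl 4-methoxy-3-methyl-7-oxocyclohepta-1,3,5-triene-1-carboxylate | COC1=C(C)C=C(C(=O)OCC[Si](C)(C)C)C(=O)C=C1 | intermediate
15 | (3,4,5-trimethoxyphenyl)boronic acid | COc1cc(B(O)O)cc(OC)c1OC | starting material
16 | 2-(trimethylsilyl)ethyl (7R)-5-methoxy-6-methyl-2-oxo-7-(3,4,5-trimethoxyphenyl)cyclohepta-3,5-diene-1-carboxylate (C1 epimers and enol in equilibrium) | COC1=C(C)[C@@H](c2cc(OC)c(OC)c(OC)c2)C(C(=O)OCC[Si](C)(C)C)C(=O)C=C1 | intermediate
17 | (7R)-5-methoxy-6-methyl-2-oxo-7-(3,4,5-trimethoxyphenyl)cyclohepta-3,5-diene-1-carboxylic acid (C1 epimers and enol in equilibrium) | COC1=C(C)[C@@H](c2cc(OC)c(OC)c(OC)c2)C(C(=O)O)C(=O)C=C1 | intermediate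
18 | (1R,5R,8R,9R)-5-methoxy-9-methyl-8-(3,4,5-trimethoxyphenyl)-6-oxabicyclo[3.2.2]non-3-ene-2,7-dione (aryl on the lactone side, methyl on the enone side) | O=C1C=C[C@@]2(OC)OC(=O)[C@@H]1[C@H](c1cc(OC)c(OC)c(OC)c1)[C@H]2C | intermediate
19 | (1R,5S,8R,9R)-3-iodo-5-methoxy-9-methyl-8-(3,4,5-trimethoxyphenyl)-6-oxabicyclo[3.2.2]non-3-ene-2,7-dione | O=C1C(I)=C[C@@]2(OC)OC(=O)[C@@H]1[C@H](c1cc(OC)c(OC)c(OC)c1)[C@H]2C | intermediate
20 | (1R,5S,8R,9R)-5-methoxy-9-methyl-3-(prop-2-enyl)-8-(3,4,5-trimethoxyphenyl)-6-oxabicyclo[3.2.2]non-3-ene-2,7-dione | C=CCC1=C[C@@]2(OC)OC(=O)[C@@H](C1=O)[C@H](c1cc(OC)c(OC)c(OC)c1)[C@H]2C | target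

## Step count and risks

Total: 11 steps. Longest linear sequence: 9 steps (1, 2, 3, 6, 7, 8, 9, 10, 11); the ketal branch (4, 5) joins at step 6.

**Step 8 (proposed new method).** The likely failures are transfer of the aryl group to another ring position (the CH next to the carbonyl on the unsubstituted side, in a 1,8-sense), poor turnover because the tropone binds rhodium as a diene or is too stabilised to insert, and weak facial discrimination on a ring with no nearby stereo-differentiating group. The fallback sets out from 14 and uses the classical stoichiometric organocopper 1,4-addition to a 2-alkoxycarbonyl enone: ArMgBr (Ar = 3,4,5-trimethoxyphenyl, from 5-bromo-1,2,3-trimethoxybenzene), CuBr·SMe2 and Me3SiCl in THF at −78 °C. This should give racemic 2-(trimethylsilyl)ethyl 5-methoxy-6-methyl-2-oxo-7-(3,4,5-trimethoxyphenyl)cyclohepta-3,5-diene-1-carboxylate F1, whose enantiomers would be separated by preparative chromatography on a chiral stationary phase; the (7R) enantiomer is 16, where the route is rejoined.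

**Step 6 (key step).** The vinylcarbene may be diverted to the C3=C4 bond of the pyrone (five-membered annulation or cyclopropanation), since that CH is the unhindered Michael position while C6 is hindered and carries a donor. The cycloaddition may also become slower than self-consumption of 11. The fallback sets out from 11 and builds the same ring from the cyclopropene as a two-carbon partner:
- Vinylic lithiation (n-BuLi, THF, −78 °C) and acylation with 2-(trimethylsilyl)ethyl chloroformate would give 2-(trimethylsilyl)ethyl 6,6-dimethyl-4,8-dioxaspiro[2.5]oct-1-ene-1-carboxylate F2.
- Diels–Alder reaction of this strained, electron-poor alkene with 2-methoxy-3-methylbuta-1,3-diene ("para" orientation of methoxy and ester) would give 2-(trimethylsilyl)ethyl 4-methoxy-3,5',5'-trimethylspiro[bicyclo[4.1.0]hept-3-ene-7,2'-[1,3]dioxane]-1-carboxylate F3.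
- Dehydrogenation with DDQ (hydride abstraction next to the enol ether, then proton loss) would give the norcaradiene, whose electrocyclic opening is 13, where the route is rejoined.

**Step 9.** The β-keto acid may decarboxylate before it adds. Trace external acid may protonate the enol ether from the aryl face while the carboxyl closes from the other, giving the bridge on the wrong face. Adventitious water may hydrolyse the enol ether. The fallback sets out from 16 and separates the events under equilibrating conditions:
- Dilute aqueous acid (1 M HCl, THF) would hydrolyse the enol ether and let the methyl centre settle trans to aryl, giving 2-(trimethylsilyl)ethyl (6R,7R)-6-methyl-2,5-dioxo-7-(3,4,5-trimethoxyphenyl)cyclohept-3-ene-1-carboxylate F4.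
- Bu4NF would then free the acid, which is expected to exist as its ring tautomer (1R,5R,8R,9R)-5-hydroxy-9-methyl-8-(3,4,5-trimethoxyphenyl)-6-oxabicyclo[3.2.2]non-3-ene-2,7-dione F5.
- Acid-catalysed exchange of the lactol hydroxyl with methanol (camphorsulfonic acid, MeOH, trimethyl orthoformate; pseudo-ester formation) would give 18, where the route is rejoined.

**Step 3.** The dienolate may be trifluoroacetylated at carbon or oxygen, the ketene may oligomerise when the (E)-alkene is slow to reach the cisoid geometry, and the alkoxypyrone may be ring-opened on work-up. The fallback sets out from 3 and uses the dioxanedione itself as the activated acyl group. Heating 3 in toluene should let the ester oxygen close on a ring carbonyl with loss of acetone, giving 6-methoxy-5-methyl-2-oxo-2H-pyran-3-carboxylic acid F6. Mitsunobu esterification of F6 with 4 (PPh3, diisopropyl azodicarboxylate, THF, 0 °C) would give 6, where the route is rejoined.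

## Further compounds

F1 | step 8 | racemic 2-(trimethylsilyl)ethyl 5-methoxy-6-methyl-2-oxo-7-(3,4,5-trimethoxyphenyl)cyclohepta-3,5-diene-1-carboxylate | COC1=C(C)C(c2cc(OC)c(OC)c(OC)c2)C(C(=O)OCC[Si](C)(C)C)C(=O)C=C1
F2 | step 6 | 2-(trimethylsilyl)ethyl 6,6-dimethyl-4,8-dioxaspiro[2.5]oct-1-ene-1-carboxylate | CC1(C)COC2(OC1)C(C(=O)OCC[Si](C)(C)C)=C2
F3 | step 6 | 2-(trimethylsilyl)ethyl 4-methoxy-3,5',5'-trimethylspiro[bicyclo[4.1.0]hept-3-ene-7,2'-[1,3]dioxane]-1-carboxylate (racemic) | COC1=C(C)CC2(C(=O)OCC[Si](C)(C)C)C(C1)C21OCC(C)(C)CO1
F4 | step 9 | 2-(trimethylsilyl)ethyl (6R,7R)-6-methyl-2,5-dioxo-7-(3,4,5-trimethoxyphenyl)cyclohept-3-ene-1-carboxylate (C1 epimers) | O=C1C=CC(=O)[C@H](C)[C@@H](c2cc(OC)c(OC)c(OC)c2)C1C(=O)OCC[Si](C)(C)C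
F5 | step 9 | (1R,5R,8R,9R)-5-hydroxy-9-methyl-8-(3,4,5-trimethoxyphenyl)-6-oxabicyclo[3.2.2]non-3-ene-2,7-dione | O=C1C=C[C@@]2(O)OC(=O)[C@@H]1[C@H](c1cc(OC)c(OC)c(OC)c1)[C@H]2C
F6 | step 3 | 6-methoxy-5-methyl-2-oxo-2H-pyran-3-carboxylic acid | COC1=C(C)C=C(C(=O)O)C(=O)O1
A1 | alternative 1 | 2-(tert-butyldimethylsilyloxy)-5-hydroxy-9-methyl-3-(prop-2-enyl)-8-(3,4,5-trimethoxyphenyl)-6-oxabicyclo[3.2.2]non-3-en-7-one | C=CCC1=C[C@@]2(O)OC(=O)[C@@H]([C@H]1O[Si](C)(C)C(C)(C)C)[C@H](c1cc(OC)c(OC)c(OC)c1)[C@H]2C
A2 | alternative 1 | 3-[(Z)-1-(tert-butyldimethylsilyloxy)-2-(iodomethylidene)pent-4-enyl]-5-methyl-4-(3,4,5-trimethoxyphenyl)oxane-2,6-dione (3,4-trans, 4,5-trans) | C=CC/C(=C/I)[C@H](O[Si](C)(C)C(C)(C)C)[C@@H]1C(=O)OC(=O)[C@H](C)[C@H]1c1cc(OC)c(OC)c(OC)c1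
A3 | alternative 2 | 3-[(Z)-1-hydroxy-2-(iodomethylidene)pent-4-enyl]-5-methyl-4-(3,4,5-trimethoxyphenyl)oxan-2-one (3,4-trans, 4,5-trans; one carbinol epimer) | O=C1OC[C@H](C)[C@@H](c2cc(OC)c(OC)c(OC)c2)[C@@H]1[C@H](O)/C(CC=C)=C\I
A4 | alternative 2 | (5R)-5-methyl-5,6-dihydro-2H-pyran-2-one | O=C1OC[C@H](C)C=C1
A5 | alternative 2 | (Z)-2-(iodomethylidene)pent-4-enal | O=C/C(CC=C)=C\I
A6 | alternative 3 | tert-butyl 6-methyl-2,5-dioxo-3-(prop-2-enyl)-7-(3,4,5-trimethoxyphenyl)cyclohept-3-ene-1-carboxylate (1,7-cis, 6,7-trans) | C=CCC1=CC(=O)[C@H](C)[C@@H](c2cc(OC)c(OC)c(OC)c2)[C@@H](C(=O)OC(C)(C)C)C1=O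
A7 | alternative 3 | tert-butyl (Z)-3,6-dioxo-4-(prop-2-enyl)oct-4-enoate | CCC(=O)/C=C(/CC=C)C(=O)CC(=O)OC(C)(C)C
A8 | alternative 3 | 3,4,5-trimethoxybenzaldehyde | COc1cc(C=O)cc(OC)c1OC
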